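Everything rests on disconnecting the C2'–C3' bond of the second dihydrobenzofuran (O1', C2', C3', C3a', C7a', fused to ring D). Because C2' and C3' each carry an aryl group, both can first be bonded to nitrogen in a six-membered 2,4-diaryl-1,3-benzoxazine assembled from an aminophenol and an aldehyde. In the key step an anomeric amide excises that nitrogen as N2 and the two benzylic radicals pair, contracting the oxazine to the trans-dihydrofuran while the C3' configuration, set earlier by a sulfinamide auxiliary, is carried over. The precursor is an 8-bromo-benzoxazine whose C2 aryl group carries mesylates instead of ethers to keep the N,O-acetal ring closed. A sulfur ylide annulation then adds the first ring system.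

Key step: step 9

Target configuration: (2S,3S,2'S,3'S), both dihydrofuran rings trans, E-stilbene.

Assumption: the benzylide of (2S,5S)-2,5-dimethylthiolane is taken to attack an o-quinone methide through the same ylide face as in its known epoxidations of aldehydes, which corresponds to (2S) here; the enantiomeric sulfide would be used in the same way if the sense proved opposite.

Assumption: the two ortho ether groups of imine 5 are taken not to override the sulfinyl-directed chair in step 5; the (S)-sulfinamide would be used in the same way if chelation inverted the sense.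

Step 1
Reactants: 1 2-bromo-5-methoxyphenol
Product: 2 3-bromo-2-hydroxy-6-methoxybenzaldehyde
Conditions: MgCl2, Et3N, (CH2O)n, MeCN, reflux; aq HCl
Reagents that add atoms: paraformaldehyde (as formaldehyde), C=O
Why: Casnati–Skattebøl ortho-formylation, in which the phenoxide, bound to magnesium, delivers formaldehyde to the only free position ortho to the hydroxyl group, so that bromine sits unambiguously on the other side of the phenol oxygen.

Step 2
Reactants: 2 3-bromo-2-hydroxy-6-methoxybenzaldehyde
Product: 3 3-bromo-6-methoxy-2-(methoxymethoxy)benzaldehyde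
Conditions: MOMCl, i-Pr2NEt, CH2Cl2, 0 °C to rt
Reagents that add atoms: chloromethyl methyl ether, COCCl
Why: O-alkylation of the phenol to its MOM acetal masks the acidic OH for the Grignard addition and is removed later in the same acid step as the auxiliary.

Step 3
Reactants: 3 3-bromo-6-methoxy-2-(methoxymethoxy)benzaldehyde; 4 (R)-2-methylpropane-2-sulfinamide
Product: 5 (R)-N-[(E)-[3-bromo-6-methoxy-2-(methoxymethoxy)phenyl]methylidene]-2-methylpropane-2-sulfinamide
Conditions: Ti(OEt)4, THF, 60 °C
Reagents that add atoms: none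
Why: Condensation to the N-tert-butanesulfinyl aldimine, with Ti(OEt)4 as Lewis acid and water scavenger, should give the E-imine without touching the aryl bromide or the acetal.

Step 4
Reactants: 6 1-bromo-3,5-dimethoxybenzene
Product: 7 (3,5-dimethoxyphenyl)magnesium bromide (titrated stock solution in THF, kept under argon)
Conditions: Mg turnings, I2 (cat.), THF, rt to 40 °C
Reagents that add atoms: magnesium, [Mg]
Why: Grignard reagent formation by insertion of magnesium into the aryl C–Br bond gives one stock solution that serves both step 5 and step 14.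

Step 5
Reactants: 5 (R)-N-[(E)-[3-bromo-6-methoxy-2-(methoxymethoxy)phenyl]methylidene]-2-methylpropane-2-sulfinamide; 7 (3,5-dimethoxyphenyl)magnesium bromide
Product: 8 (R)-N-[(S)-[3-bromo-6-methoxy-2-(methoxymethoxy)phenyl](3,5-dimethoxyphenyl)methyl]-2-methylpropane-2-sulfinamide
Conditions: 7 (THF solution), CH2Cl2, −48 °C; H2O
Reagents that add atoms: none
Why: Grignard 1,2-addition to an N-tert-butanesulfinyl imine, in which magnesium bound to the sulfinyl oxygen delivers the aryl group through a six-membered chair with the tert-butyl group equatorial, which for the (R)-sulfinyl E-imine should give the (S) carbon; the aryl bromide of 5 does not exchange with an aryl Grignard reagent at this temperature.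

Step 6
Reactants: 8 (R)-N-[(S)-[3-bromo-6-methoxy-2-(methoxymethoxy)phenyl](3,5-dimethoxyphenyl)methyl]-2-methylpropane-2-sulfinamide
Product: 9 (S)-2-[amino(3,5-dimethoxyphenyl)methyl]-6-bromo-3-methoxyphenol
Conditions: HCl (4 M in dioxane), MeOH, rt; aq NaHCO3
Reagents that add atoms: none
Why: Acidic methanolysis cleaves the N–S bond of the sulfinamide and the MOM acetal in one operation and leaves the benzylic C–N stereocentre untouched.

Step 7
Reactants: 10 2,4-dihydroxybenzaldehyde
Product: 11 4-formyl-1,3-phenylene dimethanesulfonate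
Conditions: MsCl, Et3N, CH2Cl2, 0 °C
Reagents that add atoms: methanesulfonyl chloride, CS(=O)(=O)Cl
Why: O-sulfonylation of both phenols turns the aldehyde-derived aryl ring from a donor into an acceptor, the property that later holds the N,O-acetal closed.

Step 8
Reactants: 9 (S)-2-[amino(3,5-dimethoxyphenyl)methyl]-6-bromo-3-methoxyphenol; 11 4-formyl-1,3-phenylene dimethanesulfonate
Product: 12 4-[(4S)-8-bromo-4-(3,5-dimethoxyphenyl)-5-methoxy-3,4-dihydro-2H-1,3-benzoxazin-2-yl]-1,3-phenylene dimethanesulfonate (both C2 epimers, ring tautomer of the corresponding imine)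
Conditions: 4 Å molecular sieves, CH2Cl2, rt
Reagents that add atoms: none
Why: Imine condensation followed by 6-endo-trig addition of the phenol gives the 1,3-benzoxazine, whose ring tautomer is favoured by the acceptor aryl group; C4 is untouched and the C2 epimer mixture is irrelevant because this carbon becomes a radical.

Step 9
Reactants: 12 4-[(4S)-8-bromo-4-(3,5-dimethoxyphenyl)-5-methoxy-3,4-dihydro-2H-1,3-benzoxazin-2-yl]-1,3-phenylene dimethanesulfonate
Product: 16 4-[(2S,3S)-7-bromo-3-(3,5-dimethoxyphenyl)-4-methoxy-2,3-dihydro-1-benzofuran-2-yl]-1,3-phenylene dimethanesulfonate (trans), via hydrazide adduct 13 (not isolated), via isodiazene 14 (not isolated), via diradical 15 (not isolated)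
Conditions: N-(benzyloxy)-N-(pivaloyloxy)-4-(trifluoromethyl)benzamide (1.5 equiv), degassed THF, 45 °C
Reagents that add atoms: none
Why: Proposed new method: the secondary amine of ring-closed 12 should attack the nitrogen of the anomeric amide and displace pivalate to give hydrazide adduct 13, which expels benzyl 4-(trifluoromethyl)benzoate to leave isodiazene 14; loss of N2 then gives singlet 1,5-diradical 15, an α-oxy benzylic radical at the former C2 and a diarylmethyl radical at the former C4 held together by O1 and ring D, and their coupling forms the C2'–C3' bond (C2 and C3 of 16 are C2' and C3' of the target). The closest known reaction type is the anomeric-amide nitrogen deletion of bis-benzylic secondary amines and of cyclic amines such as 2-aryl pyrrolidines and tetrahydroisoquinolines, which has not been run on an N,O-acetal. The dihydrofuran ring closes by intramolecular radical–radical recombination, which contracts the six-membered oxazine by one atom. C3' is not created but carried over from C4 of 12 (set in step 5): the radical is born with one lobe aimed at its partner, and the two ortho substituents of ring D (O1 and the methoxy group) hinder the rotation about the ring D–C bond that would exchange its faces, so coupling with retention is expected, while C2' is formed in the coupling and should come out trans (2S) because the alternative eclipses the two aryl groups. The step needs N-functionalisation to beat opening of the aminal to the imine, and the two mesylates secure this by making the C2 aryl group an acceptor, which shifts the ring–chain equilibrium to the closed amine; once nitrogen is substituted the ring can no longer open to an imine. The aryl bromide, the sulfonates and the methyl ethers are inert to the reagent and to the short-lived radicals.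

Step 10
Reactants: 16 4-[(2S,3S)-7-bromo-3-(3,5-dimethoxyphenyl)-4-methoxy-2,3-dihydro-1-benzofuran-2-yl]-1,3-phenylene dimethanesulfonate
Product: 18 (2S,3S)-7-bromo-2-(2,4-dimethoxyphenyl)-3-(3,5-dimethoxyphenyl)-4-methoxy-2,3-dihydro-1-benzofuran, via bisphenol 17 (not isolated)
Conditions: NaOH (aq), MeOH/THF, 60 °C; then Me2SO4, rt
Reagents that add atoms: dimethyl sulfate, COS(=O)(=O)OC
Why: Alkaline hydrolysis of the two aryl methanesulfonates (S–O cleavage) frees the phenoxides, which are O-methylated in the same pot (Williamson ether synthesis) to return the robust methyl ethers needed for the organolithium step; the aryl bromide is inert and the trans ring is the stable isomer, so both stereocentres should be unaffected.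

Step 11
Reactants: 18 (2S,3S)-7-bromo-2-(2,4-dimethoxyphenyl)-3-(3,5-dimethoxyphenyl)-4-methoxy-2,3-dihydro-1-benzofuran
Product: 20 [(2S,3S)-2-(2,4-dimethoxyphenyl)-3-(3,5-dimethoxyphenyl)-4-methoxy-2,3-dihydro-1-benzofuran-7-yl]methanol, via aldehyde 19 (not isolated)
Conditions: n-BuLi, THF, −78 °C; DMF; then MeOH, NaBH4, 0 °C
Reagents that add atoms: N,N-dimethylformamide, CN(C)C=O
Why: Bromine–lithium exchange is far faster than any deprotonation at −78 °C, the aryllithium is formylated by DMF (Bouveault formylation) and the crude aldehyde is reduced by NaBH4.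

Step 12
Reactants: 20 [(2S,3S)-2-(2,4-dimethoxyphenyl)-3-(3,5-dimethoxyphenyl)-4-methoxy-2,3-dihydro-1-benzofuran-7-yl]methanol; 21 (2S,5S)-2,5-dimethylthiolane
Product: 23 (2S,5S)-1-{[(2S,3S)-2-(2,4-dimethoxyphenyl)-3-(3,5-dimethoxyphenyl)-4-methoxy-2,3-dihydro-1-benzofuran-7-yl]methyl}-2,5-dimethylthiolan-1-ium tetrafluoroborate, via benzylic bromide 22 (not isolated)
Conditions: CBr4, PPh3, CH2Cl2, 0 °C; then 21, NaBF4, CH2Cl2/H2O, rt
Reagents that add atoms: sodium tetrafluoroborate, [Na+].F[B-](F)(F)F
Why: Appel bromination of the activated benzylic alcohol under neutral conditions is followed by S-alkylation of the sulfide, driven by exchange to the non-nucleophilic counter-ion; the two lone pairs of the C2-symmetric sulfide are equivalent, so a single salt should form.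

Step 13
Reactants: 24 2-bromo-4,6-dimethoxybenzaldehyde
Product: 25 2-bromo-6-hydroxy-4-methoxybenzaldehyde
Conditions: BCl3, CH2Cl2, −78 to 0 °C; H2O
Reagents that add atoms: none
Why: Chelation-directed Lewis-acid ether cleavage, in which BCl3 bound to the aldehyde oxygen removes only the methyl group ortho to the carbonyl.

Step 14
Reactants: 25 2-bromo-6-hydroxy-4-methoxybenzaldehyde; 7 (3,5-dimethoxyphenyl)magnesium bromide
Product: 26 3-bromo-2-[(3,5-dimethoxyphenyl)(hydroxy)methyl]-5-methoxyphenol (racemic)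
Conditions: 7 (THF solution, 2.2 equiv), THF, 0 °C; H2O
Reagents that add atoms: none
Why: Grignard 1,2-addition to the aldehyde, with the first equivalent consumed by the phenol; the new carbinol centre is lost again in the quinone methide.

Step 15
Reactants: 26 3-bromo-2-[(3,5-dimethoxyphenyl)(hydroxy)methyl]-5-methoxyphenol
Product: 27 3-bromo-2-[(3,5-dimethoxyphenyl)(4-methylbenzenesulfonyl)methyl]-5-methoxyphenol (racemic)
Conditions: p-TolSO2Na, HCO2H, THF/H2O, rt
Reagents that add atoms: sodium 4-methylbenzenesulfinate, [Na+].Cc1ccc(cc1)S(=O)[O-]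
Why: Acid ionises the doubly activated benzhydrol (SN1 through the protonated o-quinone methide) and the sulfinate traps it at sulfur to give a bench-stable quinone methide precursor.

Step 16
Reactants: 23 (2S,5S)-1-{[(2S,3S)-2-(2,4-dimethoxyphenyl)-3-(3,5-dimethoxyphenyl)-4-methoxy-2,3-dihydro-1-benzofuran-7-yl]methyl}-2,5-dimethylthiolan-1-ium tetrafluoroborate; 27 3-bromo-2-[(3,5-dimethoxyphenyl)(4-methylbenzenesulfonyl)methyl]-5-methoxyphenol
Product: 30 (2S,3S)-4-bromo-2-[(2S,3S)-2-(2,4-dimethoxyphenyl)-3-(3,5-dimethoxyphenyl)-4-methoxy-2,3-dihydro-1-benzofuran-7-yl]-3-(3,5-dimethoxyphenyl)-6-methoxy-2,3-dihydro-1-benzofuran, via sulfonium ylide 28 (not isolated), via o-quinone methide 29 (not isolated)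
Conditions: KOH (powder), MeCN, 0 °C to rt
Reagents that add atoms: none
Why: Formal [4+1] annulation of a sulfonium ylide with an o-quinone methide, in which base releases both partners, the benzylide adds to the exocyclic methide carbon and the phenoxide displaces the sulfide in a 5-exo-tet SN2 step with inversion; the C2-symmetric sulfide shields one face of the ylide and so should set C2 as (S), and the anti betaine leads to the trans ring and so to (3S).

Step 17
Reactants: 30 (2S,3S)-4-bromo-2-[(2S,3S)-2-(2,4-dimethoxyphenyl)-3-(3,5-dimethoxyphenyl)-4-methoxy-2,3-dihydro-1-benzofuran-7-yl]-3-(3,5-dimethoxyphenyl)-6-methoxy-2,3-dihydro-1-benzofuran; 31 1-ethenyl-4-methoxybenzene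
Product: 32 (2S,3S)-2-[(2S,3S)-2-(2,4-dimethoxyphenyl)-3-(3,5-dimethoxyphenyl)-4-methoxy-2,3-dihydro-1-benzofuran-7-yl]-3-(3,5-dimethoxyphenyl)-6-methoxy-4-[(E)-2-(4-methoxyphenyl)ethenyl]-2,3-dihydro-1-benzofuran
Conditions: Pd2(dba)3, [HP(t-Bu)3]BF4, Cy2NMe, 1,4-dioxane, 100 °C
Reagents that add atoms: none
Why: Mizoroki–Heck reaction, in which the bulky electron-rich phosphine lets zerovalent palladium insert into the hindered aryl bromide and syn β-hydride elimination gives the E-stilbene.

Step 18
Reactants: 32 (2S,3S)-2-[(2S,3S)-2-(2,4-dimethoxyphenyl)-3-(3,5-dimethoxyphenyl)-4-methoxy-2,3-dihydro-1-benzofuran-7-yl]-3-(3,5-dimethoxyphenyl)-6-methoxy-4-[(E)-2-(4-methoxyphenyl)ethenyl]-2,3-dihydro-1-benzofuran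
Product: 33 CNP0397447.1, (2S,3S,2'S,3'S)-nonaphenol
Conditions: BBr3, CH2Cl2, −78 °C to rt; then H2O
Reagents that add atoms: none
Why: Lewis-acid ether cleavage by BBr3 should remove all nine methyl groups as bromomethane, and since both dihydrofurans are the thermodynamically preferred trans isomers, a reversible opening at C2 or C2' would not change their configuration.

Compound list
1 | 2-bromo-5-methoxyphenol | COc1ccc(Br)c(O)c1 | starting material
2 | 3-bromo-2-hydroxy-6-methoxybenzaldehyde | COc1ccc(Br)c(O)c1C=O | intermediate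
3 | 3-bromo-6-methoxy-2-(methoxymethoxy)benzaldehyde | COCOc1c(Br)ccc(OC)c1C=O | intermediate
4 | (R)-2-methylpropane-2-sulfinamide | CC(C)(C)[S@@](=O)N | starting material
5 | (R)-N-[(E)-[3-bromo-6-methoxy-2-(methoxymethoxy)phenyl]methylidene]-2-methylpropane-2-sulfinamide | COCOc1c(Br)ccc(OC)c1/C=N/[S@](=O)C(C)(C)C | intermediate
6 | 1-bromo-3,5-dimethoxybenzene | COc1cc(Br)cc(OC)c1 | starting material
7 | (3,5-dimethoxyphenyl)magnesium bromide, stock solution in THF | COc1cc([Mg]Br)cc(OC)c1 | intermediate
8 | (R)-N-[(S)-[3-bromo-6-methoxy-2-(methoxymethoxy)phenyl](3,5-dimethoxyphenyl)methyl]-2-methylpropane-2-sulfinamide | COCOc1c(Br)ccc(OC)c1[C@H](c1cc(OC)cc(OC)c1)N[S@](=O)C(C)(C)C | intermediate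
9 | (S)-2-[amino(3,5-dimethoxyphenyl)methyl]-6-bromo-3-methoxyphenol | COc1ccc(Br)c(O)c1[C@@H](N)c1cc(OC)cc(OC)c1 | intermediate
10 | 2,4-dihydroxybenzaldehyde | O=Cc1ccc(O)cc1O | starting material
11 | 4-formyl-1,3-phenylene dimethanesulfonate | CS(=O)(=O)Oc1ccc(C=O)c(OS(C)(=O)=O)c1 | intermediate
12 | 4-[(4S)-8-bromo-4-(3,5-dimethoxyphenyl)-5-methoxy-3,4-dihydro-2H-1,3-benzoxazin-2-yl]-1,3-phenylene dimethanesulfonate, C2 epimers | COc1ccc(Br)c2OC(c3ccc(OS(C)(=O)=O)cc3OS(C)(=O)=O)N[C@@H](c3cc(OC)cc(OC)c3)c12 | intermediate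
13 | hydrazide adduct: N3 of 12 bonded to the nitrogen of N-(benzyloxy)-4-(trifluoromethyl)benzamide, C4 (S) | COc1ccc(Br)c2OC(c3ccc(OS(C)(=O)=O)cc3OS(C)(=O)=O)N(N(OCc3ccccc3)C(=O)c3ccc(cc3)C(F)(F)F)[C@@H](c3cc(OC)cc(OC)c3)c12 | intermediate
14 | isodiazene (1,1-diazene) of 12: ring nitrogen carries a terminal nitrogen, C4 (S) | COc1ccc(Br)c2OC(c3ccc(OS(C)(=O)=O)cc3OS(C)(=O)=O)[N+](=[N-])[C@@H](c3cc(OC)cc(OC)c3)c12 | intermediate
15 | 1,5-diradical: aryl(aryloxy)methyl radical on O1 and diarylmethyl radical ortho to it on ring D | COc1ccc(Br)c(O[CH]c2ccc(OS(C)(=O)=O)cc2OS(C)(=O)=O)c1[CH]c1cc(OC)cc(OC)c1 | intermediate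
16 | 4-[(2S,3S)-7-bromo-3-(3,5-dimethoxyphenyl)-4-methoxy-2,3-dihydro-1-benzofuran-2-yl]-1,3-phenylene dimethanesulfonate | COc1ccc(Br)c2O[C@H](c3ccc(OS(C)(=O)=O)cc3OS(C)(=O)=O)[C@@H](c3cc(OC)cc(OC)c3)c12 | intermediate
17 | 4-[(2S,3S)-7-bromo-3-(3,5-dimethoxyphenyl)-4-methoxy-2,3-dihydro-1-benzofuran-2-yl]benzene-1,3-diol | COc1ccc(Br)c2O[C@H](c3ccc(O)cc3O)[C@@H](c3cc(OC)cc(OC)c3)c12 | intermediate
18 | (2S,3S)-7-bromo-2-(2,4-dimethoxyphenyl)-3-(3,5-dimethoxyphenyl)-4-methoxy-2,3-dihydro-1-benzofuran | COc1ccc(Br)c2O[C@H](c3ccc(OC)cc3OC)[C@@H](c3cc(OC)cc(OC)c3)c12 | intermediate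
19 | (2S,3S)-2-(2,4-dimethoxyphenyl)-3-(3,5-dimethoxyphenyl)-4-methoxy-2,3-dihydro-1-benzofuran-7-carbaldehyde | COc1ccc(C=O)c2O[C@H](c3ccc(OC)cc3OC)[C@@H](c3cc(OC)cc(OC)c3)c12 | intermediate
20 | [(2S,3S)-2-(2,4-dimethoxyphenyl)-3-(3,5-dimethoxyphenyl)-4-methoxy-2,3-dihydro-1-benzofuran-7-yl]methanol | COc1ccc(CO)c2O[C@H](c3ccc(OC)cc3OC)[C@@H](c3cc(OC)cc(OC)c3)c12 | intermediate
21 | (2S,5S)-2,5-dimethylthiolane | C[C@H]1CC[C@H](C)S1 | starting material
22 | (2S,3S)-7-(bromomethyl)-2-(2,4-dimethoxyphenyl)-3-(3,5-dimethoxyphenyl)-4-methoxy-2,3-dihydro-1-benzofuran | COc1ccc(CBr)c2O[C@H](c3ccc(OC)cc3OC)[C@@H](c3cc(OC)cc(OC)c3)c12 | intermediate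
23 | (2S,5S)-1-{[(2S,3S)-2-(2,4-dimethoxyphenyl)-3-(3,5-dimethoxyphenyl)-4-methoxy-2,3-dihydro-1-benzofuran-7-yl]methyl}-2,5-dimethylthiolan-1-ium tetrafluoroborate | COc1ccc(C[S+]3[C@@H](C)CC[C@@H]3C)c2O[C@H](c3ccc(OC)cc3OC)[C@@H](c3cc(OC)cc(OC)c3)c12.F[B-](F)(F)F | intermediate
24 | 2-bromo-4,6-dimethoxybenzaldehyde | COc1cc(OC)c(C=O)c(Br)c1 | starting material
25 | 2-bromo-6-hydroxy-4-methoxybenzaldehyde | COc1cc(O)c(C=O)c(Br)c1 | intermediate
26 | 3-bromo-2-[(3,5-dimethoxyphenyl)(hydroxy)methyl]-5-methoxyphenol, racemic | COc1cc(O)c(C(O)c2cc(OC)cc(OC)c2)c(Br)c1 | intermediate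
27 | 3-bromo-2-[(3,5-dimethoxyphenyl)(4-methylbenzenesulfonyl)methyl]-5-methoxyphenol, racemic | COc1cc(O)c(C(c2cc(OC)cc(OC)c2)S(=O)(=O)c2ccc(C)cc2)c(Br)c1 | intermediate
28 | sulfonium ylide of 23 (benzylic carbanion next to the thiolanium sulfur) | COc1ccc([CH-][S+]3[C@@H](C)CC[C@@H]3C)c2O[C@H](c3ccc(OC)cc3OC)[C@@H](c3cc(OC)cc(OC)c3)c12 | intermediate
29 | 5-bromo-6-[(3,5-dimethoxyphenyl)methylidene]-3-methoxycyclohexa-2,4-dien-1-one | COC1=CC(=O)C(=Cc2cc(OC)cc(OC)c2)C(Br)=C1 | intermediate
30 | (2S,3S)-4-bromo-2-[(2S,3S)-2-(2,4-dimethoxyphenyl)-3-(3,5-dimethoxyphenyl)-4-methoxy-2,3-dihydro-1-benzofuran-7-yl]-3-(3,5-dimethoxyphenyl)-6-methoxy-2,3-dihydro-1-benzofuran | Brc1cc(OC)cc2c1[C@H](c1cc(OC)cc(OC)c1)[C@@H](c1ccc(OC)c3c1O[C@H](c1ccc(OC)cc1OC)[C@H]3c1cc(OC)cc(OC)c1)O2 | intermediate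
31 | 1-ethenyl-4-methoxybenzene | C=Cc1ccc(OC)cc1 | starting material
32 | nonamethyl ether of the target, (2S,3S,2'S,3'S), E-alkene | COc1ccc(/C=C/c2cc(OC)cc3c2[C@H](c2cc(OC)cc(OC)c2)[C@@H](c2ccc(OC)c4c2O[C@H](c2ccc(OC)cc2OC)[C@H]4c2cc(OC)cc(OC)c2)O3)cc1 | intermediate
33 | CNP0397447.1, 4-[(2S,3S)-3-(3,5-dihydroxyphenyl)-7-[(2S,3S)-3-(3,5-dihydroxyphenyl)-6-hydroxy-4-[(E)-2-(4-hydroxyphenyl)ethenyl]-2,3-dihydro-1-benzofuran-2-yl]-4-hydroxy-2,3-dihydro-1-benzofuran-2-yl]benzene-1,3-diol | Oc1ccc(/C=C/c2cc(O)cc3c2[C@H](c2cc(O)cc(O)c2)[C@@H](c2ccc(O)c4c2O[C@H](c2ccc(O)cc2O)[C@H]4c2cc(O)cc(O)c2)O3)cc1 | target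

Total step count: 18. Longest linear sequence: 13 steps (steps 1–3, 5–6, 8–12, 16–18).

Steps most likely to fail

Step 9. N-functionalisation could lose against opening of the aminal to the unreactive imine, or the diradical could rotate about the ring D–C bond before it couples, which would erase the C3' configuration or close the ring cis. The fallback builds the same ring by the ylide annulation that the route already uses in step 16. It sets out from 2. Two equivalents of Grignard reagent 7 would give 6-bromo-2-[(3,5-dimethoxyphenyl)(hydroxy)methyl]-3-methoxyphenol F1. p-TolSO2Na in HCO2H would convert this into 6-bromo-2-[(3,5-dimethoxyphenyl)(4-methylbenzenesulfonyl)methyl]-3-methoxyphenol F2. Commercial 2,4-dimethoxybenzyl alcohol, sulfide 21 and HBF4·OEt2 would give (2S,5S)-1-[(2,4-dimethoxyphenyl)methyl]-2,5-dimethylthiolan-1-ium tetrafluoroborate F3. KOH in MeCN would then release 2-bromo-6-[(3,5-dimethoxyphenyl)methylidene]-5-methoxycyclohexa-2,4-dien-1-one F4 and the ylide (2,4-dimethoxyphenyl)[(2S,5S)-2,5-dimethylthiolan-1-ium-1-yl]methanide F5. Their [4+1] annulation would come back to the route at 18, in place of steps 2, 3 and 5 to 10.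

Step 16. The chiral benzylide could add to the quinone methide with poor facial selectivity, and the union of two congested carbons could be slow enough for the quinone methide to oligomerise. The fallback replaces reagent control of the absolute configuration by separation of diastereomers. It sets out from 20, which would be brominated to 22 as in step 12 and quaternised with tetrahydrothiophene and NaBF4 to 1-{[(2S,3S)-2-(2,4-dimethoxyphenyl)-3-(3,5-dimethoxyphenyl)-4-methoxy-2,3-dihydro-1-benzofuran-7-yl]methyl}thiolan-1-ium tetrafluoroborate F6. With sulfone 27 and KOH, this salt would release the unhindered sulfonium ylide F7, which would add to 29 with the usual trans preference but without facial bias. This would give 30 together with its (2R,3R,2'S,3'S) isomer F8; because the (2'S,3'S) unit is fixed, the two are diastereomers and would be separated by chromatography, which comes back to the route at 30.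

Step 18. The Lewis acid could open a dihydrofuran ring at C2 or C2', or make the stilbene cyclise onto a neighbouring electron-rich ring. The fallback removes the methyl groups by SN2 attack of a thiolate under basic conditions instead: 32 with excess NaSEt in DMF at 130 °C under argon, followed by acidification, would give 33 directly, with no new isolated compound.

Further compounds
F1 | step 9 | 6-bromo-2-[(3,5-dimethoxyphenyl)(hydroxy)methyl]-3-methoxyphenol | COc1ccc(Br)c(O)c1C(O)c1cc(OC)cc(OC)c1
F2 | step 9 | 6-bromo-2-[(3,5-dimethoxyphenyl)(4-methylbenzenesulfonyl)methyl]-3-methoxyphenol | COc1ccc(Br)c(O)c1C(c1cc(OC)cc(OC)c1)S(=O)(=O)c1ccc(C)cc1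
F3 | step 9 | (2S,5S)-1-[(2,4-dimethoxyphenyl)methyl]-2,5-dimethylthiolan-1-ium tetrafluoroborate | COc1ccc(C[S+]2[C@@H](C)CC[C@@H]2C)c(OC)c1.F[B-](F)(F)F
F4 | step 9 | 2-bromo-6-[(3,5-dimethoxyphenyl)methylidene]-5-methoxycyclohexa-2,4-dien-1-one | COC1=CC=C(Br)C(=O)C1=Cc1cc(OC)cc(OC)c1
F5 | step 9 | (2,4-dimethoxyphenyl)[(2S,5S)-2,5-dimethylthiolan-1-ium-1-yl]methanide | COc1ccc([CH-][S+]2[C@@H](C)CC[C@@H]2C)c(OC)c1
F6 | step 16 | 1-{[(2S,3S)-2-(2,4-dimethoxyphenyl)-3-(3,5-dimethoxyphenyl)-4-methoxy-2,3-dihydro-1-benzofuran-7-yl]methyl}thiolan-1-ium tetrafluoroborate | COc1ccc(C[S+]3CCCC3)c2O[C@H](c3ccc(OC)cc3OC)[C@@H](c3cc(OC)cc(OC)c3)c12.F[B-](F)(F)F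
F7 | step 16 | sulfonium ylide of F6 (benzylic carbanion next to the thiolanium sulfur) | COc1ccc([CH-][S+]3CCCC3)c2O[C@H](c3ccc(OC)cc3OC)[C@@H](c3cc(OC)cc(OC)c3)c12
F8 | step 16 | (2R,3R)-4-bromo-2-[(2S,3S)-2-(2,4-dimethoxyphenyl)-3-(3,5-dimethoxyphenyl)-4-methoxy-2,3-dihydro-1-benzofuran-7-yl]-3-(3,5-dimethoxyphenyl)-6-methoxy-2,3-dihydro-1-benzofuran | Brc1cc(OC)cc2c1[C@@H](c1cc(OC)cc(OC)c1)[C@H](c1ccc(OC)c3c1O[C@H](c1ccc(OC)cc1OC)[C@H]3c1cc(OC)cc(OC)c1)O2
F0 | step 18 | none | none
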